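The bonds at C4 of the chroman-2-one that the plan cuts are C4–C1' (catechol ring) and C4–C3, with C4–C4a kept. C4 is a diarylmethine carbon between ring A and the catechol ring, and before C3 is attached it has no hydrogen-bearing sp3 neighbour. The formyl carbon of a ring A aldehyde can therefore become C4 through a palladium carbene. In one operation the key step joins that carbon to the catechol aryl group of an aryl bromide and to dimethyl malonate, and sets (R)-C4 under chiral bisphosphine control. Its precursor is the N-tosylhydrazone of 2,4-bis(benzyloxy)-5-[2-(3,4-dimethoxyphenyl)ethyl]benzaldehyde, whose ortho benzyloxy oxygen ends as lactone O1.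

Key step: step 4

Remark 1: C4 is (R) in the target (C4a > C1' of the catechol ring > C3 > H), and the ranking ring A > catechol ring > side-chain carbon > H holds for the open-chain malonate and propanoates too, so the descriptor stays (R) from step 4 to the end.

Remark 2: the sense of induction of the bisphosphine in step 4 cannot be predicted with confidence; a first run shows which enantiomer of H8-BINAP delivers the (R)-malonate, and that one is taken.

Step 1
Reactants: 1 5-bromo-2,4-dihydroxybenzaldehyde
Product: 2 2,4-bis(benzyloxy)-5-bromobenzaldehyde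
Conditions: BnBr (2.5 equiv), K2CO3 (3 equiv), DMF, 60 °C
Reagents that add atoms: benzyl bromide, BrCc1ccccc1
Why: Williamson ether synthesis; excess benzyl bromide in warm DMF should alkylate both phenoxides, including the hydrogen-bonded 2-OH, while the aldehyde and the aryl bromide are inert to K2CO3.

Step 2
Reactants: 3 3,4-dimethoxystyrene; 2 2,4-bis(benzyloxy)-5-bromobenzaldehyde
Product: 5 2,4-bis(benzyloxy)-5-[2-(3,4-dimethoxyphenyl)ethyl]benzaldehyde, via B-alkyl-9-BBN adduct 4 (not isolated)
Conditions: 3 (1.4 equiv), 9-BBN (1.3 equiv), THF, 0 °C to rt; then 2, Pd(dppf)Cl2 (5 mol%), K3PO4 (3 M aq, 3 equiv), DMF, 60 °C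
Reagents that add atoms: none
Why: B-alkyl Suzuki–Miyaura coupling; anti-Markovnikov hydroboration of the styrene gives the primary alkylborane, which as its hydroxyborate transfers the 2-arylethyl group to the aryl bromide, and the styrene is kept in excess over 9-BBN so that no B–H remains to reduce the aldehyde.

Step 3
Reactants: 5 2,4-bis(benzyloxy)-5-[2-(3,4-dimethoxyphenyl)ethyl]benzaldehyde
Product: 6 N'-[(E)-{2,4-bis(benzyloxy)-5-[2-(3,4-dimethoxyphenyl)ethyl]phenyl}methylidene]-4-methylbenzenesulfonohydrazide
Conditions: TsNHNH2 (1.05 equiv), MeOH, 50 °C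
Reagents that add atoms: 4-methylbenzenesulfonohydrazide, Cc1ccc(cc1)S(=O)(=O)NN
Why: Condensation of an aryl aldehyde with tosylhydrazide to the (E)-N-tosylhydrazone, which should crystallise from methanol; no other group in 5 reacts.

Step 4
Reactants: 6 N'-[(E)-{2,4-bis(benzyloxy)-5-[2-(3,4-dimethoxyphenyl)ethyl]phenyl}methylidene]-4-methylbenzenesulfonohydrazide; 7 4-bromo-1,2-bis(benzyloxy)benzene; 8 dimethyl malonate
Product: 10 dimethyl 2-[(R)-[3,4-bis(benzyloxy)phenyl]{2,4-bis(benzyloxy)-5-[2-(3,4-dimethoxyphenyl)ethyl]phenyl}methyl]propanedioate, via aryldiazomethane 9 (not isolated)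
Conditions: Pd2(dba)3 (2.5 mol%), H8-BINAP (6 mol%, the enantiomer that gives the (R)-malonate), 7 (1.3 equiv), 8 (2.5 equiv), Cs2CO3 (3.5 equiv), 1,4-dioxane, 70 °C, 6 added slowly
Reagents that add atoms: none
Why: Proposed new method: Cs2CO3 should convert 6 slowly into aryldiazomethane 9 (Bamford–Stevens), which meets the aryl palladium bromide (divalent palladium) formed by oxidative addition of 7 to zerovalent palladium and gives an aryl palladium carbene; 1,1-migratory insertion of the catechol aryl group forms C4–C1' and a diarylmethyl palladium that has no β-hydrogen and so persists as a cationic η3-benzyl complex, which the caesium enolate of 8 attacks at the benzylic carbon from the face opposite palladium to form C4–C3 and return zerovalent palladium. The closest known reaction types are the palladium-catalysed coupling of aryl halides with N-tosylhydrazones by carbene migratory insertion, malonate trapping of η3-allyl palladium intermediates made in that way from vinyl halides, and palladium-catalysed benzylic alkylation of diarylmethyl carbonates with malonates; their combination on a diarylmethyl centre with asymmetric induction is untested. No ring is closed. C4 is the only new stereocentre and is controlled by the chiral bisphosphine: the palladium-bound configuration is created in the migratory insertion inside the ligand pocket and passed on with inversion by the outer-sphere attack, or, if the diastereomeric benzyl complexes equilibrate by palladium–palladium exchange (η3–η1–η3 slippage alone does not invert the palladium-bound carbon), the faster-reacting complex is selected in the attack itself. The step needs chemoselectivity (carbene capture before direct arylation of the malonate, malonate before sulfinate or hydrazone anion as the nucleophile, aryl migration before carbene C–H insertion into the ortho OCH2Ph group) and attack at the benzylic carbon; these should be secured by a BINAP-type ligand that arylates malonates poorly, excess malonate, slow feeding of 6 so that 9 does not accumulate, the preference of a soft stabilised carbanion for the exocyclic terminus, and the ortho benzyloxy group of ring A, which distinguishes the two aryl groups and favours η3 binding through ring A.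

Step 5
Reactants: 10 dimethyl 2-[(R)-[3,4-bis(benzyloxy)phenyl]{2,4-bis(benzyloxy)-5-[2-(3,4-dimethoxyphenyl)ethyl]phenyl}methyl]propanedioate
Product: 11 methyl (3R)-3-[3,4-bis(benzyloxy)phenyl]-3-{2,4-bis(benzyloxy)-5-[2-(3,4-dimethoxyphenyl)ethyl]phenyl}propanoate
Conditions: LiCl (3 equiv), H2O (2 equiv), DMSO, 140 °C
Reagents that add atoms: none
Why: Krapcho dealkoxycarbonylation; chloride demethylates one ester by SN2 attack, the carboxylate loses CO2 and water protonates the ester enolate, while the doubly benzylic C4–H is not acidic enough to exchange under these near-neutral conditions, so (R)-C4 should be retained.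

Step 6
Reactants: 11 methyl (3R)-3-[3,4-bis(benzyloxy)phenyl]-3-{2,4-bis(benzyloxy)-5-[2-(3,4-dimethoxyphenyl)ethyl]phenyl}propanoate
Product: 13 (4R)-4-(3,4-dihydroxyphenyl)-6-[2-(3,4-dimethoxyphenyl)ethyl]-7-hydroxy-3,4-dihydro-2H-chromen-2-one (CNP0376539.1), via tetraphenol methyl ester 12 (not isolated)
Conditions: H2 (1 atm), 10% Pd/C, THF, rt; filter under argon, evaporate; TsOH·H2O (10 mol%), PhMe, 80 °C
Reagents that add atoms: none
Why: Catalytic hydrogenolysis should cleave the four aryl benzyl ethers without touching the aryl methyl ethers or C4; acid-catalysed lactonisation (intramolecular transesterification) then closes the six-membered ring from the only phenol that can reach the ester, the ring A hydroxyl ortho to C4, with loss of methanol and no reaction at C4.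

Compound list
1 | 5-bromo-2,4-dihydroxybenzaldehyde | O=Cc1cc(Br)c(O)cc1O | starting material
2 | 2,4-bis(benzyloxy)-5-bromobenzaldehyde | O=Cc1cc(Br)c(OCc2ccccc2)cc1OCc1ccccc1 | intermediate
3 | 3,4-dimethoxystyrene (4-ethenyl-1,2-dimethoxybenzene) | C=Cc1ccc(OC)c(OC)c1 | starting material
4 | 9-[2-(3,4-dimethoxyphenyl)ethyl]-9-borabicyclo[3.3.1]nonane | COc1ccc(CCB2C3CCCC2CCC3)cc1OC | intermediate
5 | 2,4-bis(benzyloxy)-5-[2-(3,4-dimethoxyphenyl)ethyl]benzaldehyde | COc1ccc(CCc2cc(C=O)c(OCc3ccccc3)cc2OCc2ccccc2)cc1OC | intermediate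
6 | N'-[(E)-{2,4-bis(benzyloxy)-5-[2-(3,4-dimethoxyphenyl)ethyl]phenyl}methylidene]-4-methylbenzenesulfonohydrazide | COc1ccc(CCc2cc(/C=N/NS(=O)(=O)c3ccc(C)cc3)c(OCc3ccccc3)cc2OCc2ccccc2)cc1OC | intermediate
7 | 4-bromo-1,2-bis(benzyloxy)benzene | Brc1ccc(OCc2ccccc2)c(OCc2ccccc2)c1 | starting material
8 | dimethyl malonate (dimethyl propanedioate) | COC(=O)CC(=O)OC | starting material
9 | 1,5-bis(benzyloxy)-2-(diazomethyl)-4-[2-(3,4-dimethoxyphenyl)ethyl]benzene | COc1ccc(CCc2cc(C=[N+]=[N-])c(OCc3ccccc3)cc2OCc2ccccc2)cc1OC | intermediate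
10 | dimethyl 2-[(R)-[3,4-bis(benzyloxy)phenyl]{2,4-bis(benzyloxy)-5-[2-(3,4-dimethoxyphenyl)ethyl]phenyl}methyl]propanedioate | COc1ccc(CCc2cc([C@H](C(C(=O)OC)C(=O)OC)c3ccc(OCc4ccccc4)c(OCc4ccccc4)c3)c(OCc3ccccc3)cc2OCc2ccccc2)cc1OC | intermediate
11 | methyl (3R)-3-[3,4-bis(benzyloxy)phenyl]-3-{2,4-bis(benzyloxy)-5-[2-(3,4-dimethoxyphenyl)ethyl]phenyl}propanoate | COc1ccc(CCc2cc([C@H](CC(=O)OC)c3ccc(OCc4ccccc4)c(OCc4ccccc4)c3)c(OCc3ccccc3)cc2OCc2ccccc2)cc1OC | intermediate
12 | methyl (3R)-3-(3,4-dihydroxyphenyl)-3-{2,4-dihydroxy-5-[2-(3,4-dimethoxyphenyl)ethyl]phenyl}propanoate | COc1ccc(CCc2cc([C@H](CC(=O)OC)c3ccc(O)c(O)c3)c(O)cc2O)cc1OC | intermediate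
13 | (4R)-4-(3,4-dihydroxyphenyl)-6-[2-(3,4-dimethoxyphenyl)ethyl]-7-hydroxy-3,4-dihydro-2H-chromen-2-one | COc1ccc(CCc2cc3c(cc2O)OC(=O)C[C@@H]3c2ccc(O)c(O)c2)cc1OC | target

Total step count: 6
Longest linear sequence: 6 steps (1 to 13)

Steps most likely to fail

Step 4. The diarylmethyl palladium may be captured by the wrong nucleophile (sulfinate or hydrazone anion). The carbene may be lost by dimerisation or by C–H insertion into the ortho benzyloxy methylene. The malonate may be arylated directly, or the enantio-discrimination may be poor. The fallback uses known chemistry, sets out from 5 and 7 and comes back at 11, so that step 5 is no longer needed. Aldehyde 5 is olefinated with methyl (triphenylphosphoranylidene)acetate (PhMe, 80 °C, Wittig reaction) to methyl (2E)-3-{2,4-bis(benzyloxy)-5-[2-(3,4-dimethoxyphenyl)ethyl]phenyl}prop-2-enoate F1. Bromide 7 is converted by bromine–lithium exchange and borylation (n-BuLi, THF, −78 °C; B(OiPr)3; aq HCl) into [3,4-bis(benzyloxy)phenyl]boronic acid F2. Rhodium-catalysed asymmetric conjugate addition (Hayashi–Miyaura) of F2 to F1 with [RhCl(C2H4)2]2, a chiral bicyclo[2.2.2]octadiene ligand, catalytic aq KOH, dioxane, 50 °C should then give 11. C4 is set by the ligand-controlled face of aryl rhodium insertion, and the diene antipode is chosen on a test run.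

Step 2. The aldehyde may be reduced by boron hydride species, or oxidative addition to the electron-rich bromide may be slow enough for the alkylborane to decay by protodeboronation. The fallback sets out from 2 and 3 and comes back at 5. Mizoroki–Heck coupling (Pd(OAc)2, P(o-tol)3, Et3N, DMF, 100 °C) should give 2,4-bis(benzyloxy)-5-[(E)-2-(3,4-dimethoxyphenyl)ethenyl]benzaldehyde F3. Its alkene is then hydrogenated chemoselectively over Pd/C poisoned with diphenyl sulfide (H2, EtOAc, rt), conditions that spare aryl benzyl ethers and the aromatic aldehyde.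

Step 5. Dealkoxycarbonylation of the hindered malonate may be incomplete, or chloride may cleave aryl ethers at the temperature required. The fallback sets out from 10 and comes back at 13. Saponification (LiOH, THF–MeOH–H2O, 60 °C; then HCl) should give 2-[(R)-[3,4-bis(benzyloxy)phenyl]{2,4-bis(benzyloxy)-5-[2-(3,4-dimethoxyphenyl)ethyl]phenyl}methyl]propanedioic acid F4. Thermal decarboxylation (DMSO, 120 °C) gives (3R)-3-[3,4-bis(benzyloxy)phenyl]-3-{2,4-bis(benzyloxy)-5-[2-(3,4-dimethoxyphenyl)ethyl]phenyl}propanoic acid F5. Hydrogenolysis (H2, Pd/C, THF) gives (3R)-3-(3,4-dihydroxyphenyl)-3-{2,4-dihydroxy-5-[2-(3,4-dimethoxyphenyl)ethyl]phenyl}propanoic acid F6, which lactonises with TsOH·H2O in PhMe at 80 °C to 13.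

Further compounds
F1 | step 4 | methyl (2E)-3-{2,4-bis(benzyloxy)-5-[2-(3,4-dimethoxyphenyl)ethyl]phenyl}prop-2-enoate | COc1ccc(CCc2cc(/C=C/C(=O)OC)c(OCc3ccccc3)cc2OCc2ccccc2)cc1OC
F2 | step 4 | [3,4-bis(benzyloxy)phenyl]boronic acid | OB(O)c1ccc(OCc2ccccc2)c(OCc2ccccc2)c1
F3 | step 2 | 2,4-bis(benzyloxy)-5-[(E)-2-(3,4-dimethoxyphenyl)ethenyl]benzaldehyde | COc1ccc(/C=C/c2cc(C=O)c(OCc3ccccc3)cc2OCc2ccccc2)cc1OC
F4 | step 5 | 2-[(R)-[3,4-bis(benzyloxy)phenyl]{2,4-bis(benzyloxy)-5-[2-(3,4-dimethoxyphenyl)ethyl]phenyl}methyl]propanedioic acid | COc1ccc(CCc2cc([C@H](C(C(=O)O)C(=O)O)c3ccc(OCc4ccccc4)c(OCc4ccccc4)c3)c(OCc3ccccc3)cc2OCc2ccccc2)cc1OC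
F5 | step 5 | (3R)-3-[3,4-bis(benzyloxy)phenyl]-3-{2,4-bis(benzyloxy)-5-[2-(3,4-dimethoxyphenyl)ethyl]phenyl}propanoic acid | COc1ccc(CCc2cc([C@H](CC(=O)O)c3ccc(OCc4ccccc4)c(OCc4ccccc4)c3)c(OCc3ccccc3)cc2OCc2ccccc2)cc1OC
F6 | step 5 | (3R)-3-(3,4-dihydroxyphenyl)-3-{2,4-dihydroxy-5-[2-(3,4-dimethoxyphenyl)ethyl]phenyl}propanoic acid | COc1ccc(CCc2cc([C@H](CC(=O)O)c3ccc(O)c(O)c3)c(O)cc2O)cc1OC
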